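## Structural features

- **Skeleton and locants.** The target is a C20 acetoxy ene-dialdehyde on a bicyclo[3.3.1]nonene core. C1 is the acetoxy-bearing one-carbon bridge and C2 the methyl-bearing bridgehead. C3–C4=C5 is the bridge carrying the enal (formyl on C5), and C6 is the formyl-bearing bridgehead. C7–C8–C9 is the saturated bridge, with the (R)-6-methylhept-5-en-2-yl chain (C1′) on C7. Ring A is C1–C2–C3–C4–C5–C6; ring B is C1–C2–C9–C8–C7–C6.
- **Stereocentres.** Five stereocentres lie in an unbroken row, C2–C1–C6–C7–C1′. In these locants they are 1R, 2R, 6R, 7S and 1′R, and both bridgeheads are quaternary.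
- **Faces of ring B.** The β face carries C3 on C2, C5 on C6 and the side chain on C7. The α face carries the C2 methyl, the C6 formyl group and the C1 oxygen, so the acetate lies over the saturated bridge and not over the enal bridge.
- **Fragile groups.** The 1,4-dialdehyde with one conjugated arm is sensitive to base, amines and oxidants. The β-acyloxy aldehyde pair C1/C6 becomes open to retro-aldol cleavage once the oxygen is free. The trisubstituted side-chain alkene is sensitive to acid and to electrophiles.
- **Real difficulty.** C6 is fully substituted and flanked by three stereocentres. The C5–C6 bond joins the α-carbons of two aldehydes, two centres of the same natural polarity.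
- **Feature the key step exploits.** Because C5–C6 is the central bond of a 1,4-dicarbonyl unit, it can be made by oxidative union of two enol ethers. Once it exists, C6 has no α-hydrogen, so later enolisation and desaturation can occur only at C5/C4.
- **Chiral pool match.** Ring B with its C2 methyl, C1 oxygen and C7 side chain (C1′ already R) is the carbon framework of (R)-xanthorrhizol.

## Logic of the disconnections

**22 ⇒ 20 (through 21).** The C4=C5 double bond is removed, formally returning hydrogen to C4 and C5. This leaves a saturated ring A whose two formyl-bearing carbons are the two ends of one bond. The forward step must enolise only the C5 aldehyde and eliminate only toward C4. Both follow from C6 being quaternary.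

**20 ⇒ 19 ⇒ 18.** The acetyl C–O bond at C1 is cut, then the two aldehydes are returned to dimethyl acetals and the C1 oxygen to a silyl ether. This lets the oxidation step be run on a substrate without free carbonyl or hydroxyl groups. The forward demand is one acid treatment that hydrolyses a neopentyl acetal and a hindered silyl ether without touching the side-chain alkene, followed by acylation of a hindered alcohol.

**18 ⇒ 17 (key).** The C5–C6 bond is cut. Two like-polarised carbons are joined here, so the forward step must be oxidative. The cut removes ring A and the quaternary stereocentre C6 together and leaves a monocyclic ring B carrying two enol ethers. The forward step needs the C2 chain axial on ring B, an oxidation window between the enol ethers and the side-chain alkene, and ring closure faster than solvent capture.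

**17 ⇒ 15 (through 16).** Both enol ether double bonds are traced back to dimethyl acetals and the C1 silyl ether to the free alcohol. The gain is a stable storage form and the making of both enol ethers in one operation. The forward step must remove a hindered C6 hydrogen next to an oxocarbenium ion and must not ionise the allylic silyl ether it creates.

**15 ⇒ 12 + 13 (through 14).** The bond between C5 and the chain's terminal carbon is cut. A three-carbon allyl unit is far easier to attach to a hindered enolate than a four-carbon unit, and the fourth carbon can be added at the alkene terminus. The forward step needs linear selectivity and must leave the trisubstituted alkene alone.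

**12 ⇒ 11.** The C1–H bond is cut. The forward hydride must arrive from the β face, syn to the axial allyl group, to give the α (axial) alcohol.

**11 ⇒ 8 + 9 (through 10).** The bond from C6 to its one-carbon substituent is cut. C6 is the only enolisable position of 8, and 9 delivers the carbon already at the aldehyde oxidation level and already masked. The electrophile must choose the silyl enol ether over the two alkenes.

**8 ⇒ 6 + 7.** The C2–C3 bond is cut. The quaternary stereocentre C2 is made by allylating a tetrasubstituted enolate of defined regiochemistry. The allyl group must enter on the face of the C7 side chain, which both the ligand and the substrate should favour.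

**6 ⇒ 5 ⇒ 4.** The silyl enol ether is returned to the ketone and the C7–H bond is cut. C7 is set by a ligand-controlled conjugate hydride addition to a 3-alkylcyclohexenone. The C2 centre is left unset because it is planar in 6.

**4 ⇒ 2 ⇒ 1.** The enone is traced to the arene by dearomatisation. Ring B, the C2 methyl, the C1 oxygen and C1′ with its configuration all come from 1. The forward reduction must leave methyl, oxygen and side chain on sp2 carbons and must not disturb C1′.

## Other disconnections considered

**Alternative 1:** The cut is through C2–C3 and the bond from C6 to the future formyl carbon, with C5–C6 made afterwards by a 1,2-shift. In the forward sense a ring B α,α-dibromoketone A2 (reachable from 5) would be ionised by an amine base in a fluorinated alcohol to the bromo-oxyallyl cation spanning C2–C1–C6. The silyloxy diene A3 would capture it in a (4+3) cycloaddition to give the bridgehead bromide A1. A semipinacol shift of C5 from the carbinol carbon to C6, with loss of bromide, would then contract the seven-membered ring and leave the formyl group on C6.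
- In its favour: the plan is convergent. Both quaternary bridgeheads, the C4=C5 alkene and the carbon substituent on C5 arrive together, so no late dehydrogenation is needed; on that point it is better than the chosen plan. It uses the same xanthorrhizol-derived ring B, so it is equal on chiral-pool economy.
- Against it here: two fully substituted oxyallyl termini must bond to an acyclic, unsymmetrical diene. Regiochemistry, the choice between (4+3) and simple alkylation or (3+2) addition, and the facial choice next to C7 are all open in an intermolecular step. The ring contraction needs ionisation of a bridgehead α-keto bromide with the migrating bond anti-periplanar, and quasi-Favorskii contraction could compete. The C1 ketone must be reduced before any aldehyde is unveiled.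
- Comparison: in the chosen plan the one new stereocentre of the key step is fixed by a tether and the bond is formed intramolecularly, so mechanistic control is better there. The step count of Alternative 1 should be similar or slightly lower.

**Alternative 2:** The cut is the C1–C6 bond. In the forward sense the cyclooctene aldehyde A5, activated by Me2AlCl, would undergo a transannular carbonyl-ene reaction. C1 bonds to C6, a C4 hydrogen passes to oxygen and the alkene moves to C4=C5, giving A4.
- In its favour: one step divides the eight-membered ring into both six-membered rings, creates quaternary C6 and the C1 carbinol and places the alkene correctly. Both formyl carbons travel as silyl-protected primary alcohols, which are sturdier than the acetals and aldehydes of the chosen plan; that is a point where it is better. Control of C6 by transannular geometry is the equal of tether control, and no late dehydrogenation is needed.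
- Against it here: A5 has no chiral-pool counterpart. It is a medium ring with a tetrasubstituted alkene, quaternary C2 and the C7/C1′ pair, and it must be built first; ring B of xanthorrhizol cannot be used because the ene step itself makes ring B. The transferred hydrogen could also come from the C5 silyloxymethyl group. The hydroxyl should land over the alkene bridge, which is the C1 epimer, so an oxidation–reduction pair is added; that reduction should at least be well biased.
- Comparison: the ene step is concerted and clean, but the route to its substrate is longer and less secure than the thirteen steps of the chosen plan.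

**Alternative 3:** The cuts are the C6–CH2NO2 bond and the C4=C5 bond. In the forward sense the dialdehyde A7 and nitromethane A8 would react under secondary amine and acid catalysis. Iminium activation of the cyclohexylidene acetaldehyde lets the nitronate add to C6, and the C5 enamine so formed condenses with the tethered aldehyde C4 to give A6. A Nef reaction would then convert CH2NO2 into the C6 formyl group.
- In its favour: it is metal-free. Ring A, quaternary C6 and the enal are made in one flask, the acetate can be in place from the start and no dehydrogenation is needed, so its end-game is the better one. Reversible conjugate addition could funnel material through the only epimer able to cyclise.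
- Against it here: iminium-mediated addition to a β,β-disubstituted enal to make a quaternary carbon is the least favourable case of this chemistry. The C6 face is chosen in an intermolecular event and not by a tether. The C1 acetate sits γ to the dienamine and could be lost by vinylogous elimination. The Nef conversion of a neopentyl primary nitro group next to an enal and an ester is harsh. A7 still requires all of ring B's stereochemistry plus two differentiated aldehydes.
- Comparison: it would be shorter on paper, but it is less certain mechanistically than the chosen anodic closure.

Key step: step 10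

Remark on the chemistry: 1 is taken as the commercial natural product of (R) configuration. The C2 epimers before step 4, the C5 epimers after step 10 and the enol ether geometric isomers are carried as mixtures, because each of these centres later becomes planar.

Step 1
Reactants: 1 (R)-xanthorrhizol
Product: 2 (R)-xanthorrhizol methyl ether
Conditions: MeI, K2CO3, acetone, reflux
Reagents that add atoms: iodomethane, CI
Why: Williamson O-methylation of the phenoxide; the ether is needed because a phenoxide resists dissolving-metal reduction, and no stereocentre is touched.

Step 2
Reactants: 2 (R)-xanthorrhizol methyl ether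
Product: 4 6-methyl-3-[(2R)-6-methylhept-5-en-2-yl]cyclohex-2-en-1-one (both C6 epimers), via dihydroanisole 3 (not isolated)
Conditions: Li, NH3 (l), THF, t-BuOH, −78 → −33 °C; NH4Cl; then 1 M aq. HCl, THF, rt
Reagents that add atoms: water, O
Why: Birch reduction puts the new hydrogens on the two unsubstituted carbons that keep methoxy, methyl and side chain on sp2 carbons; mild acid then hydrolyses the enol ether and moves the ring alkene into conjugation with the ketone, while the isolated trisubstituted alkene is inert to dissolving metal and the short mild acid treatment should not enolise toward C1′.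

Step 3
Reactants: 4 6-methyl-3-[(2R)-6-methylhept-5-en-2-yl]cyclohex-2-en-1-one
Product: 5 (5R)-2-methyl-5-[(2R)-6-methylhept-5-en-2-yl]cyclohexan-1-one (both C2 epimers)
Conditions: Cu(OAc)2·H2O (cat.), (R)-DTBM-SEGPHOS (cat.), (EtO)2MeSiH, t-BuOH, toluene, 0 °C
Reagents that add atoms: none
Why: Ligand-controlled asymmetric conjugate reduction of a 3-alkylcyclohexenone by a bisphosphine-ligated copper hydride; the ligand chooses the face of the β-carbon and so should set the ring stereocentre (5R here, C7 S in the target) independently of C1′, with the ligand antipode used if a test shows the opposite sense; the isolated alkene does not react.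

Step 4
Reactants: 5 (5R)-2-methyl-5-[(2R)-6-methylhept-5-en-2-yl]cyclohexan-1-one
Product: 6 (4R)-1-methyl-4-[(2R)-6-methylhept-5-en-2-yl]-2-(trimethylsilyloxy)cyclohex-1-ene
Conditions: TMSCl, NaI, Et3N, MeCN, rt
Reagents that add atoms: chlorotrimethylsilane, C[Si](C)(C)Cl
Why: Enol silylation under equilibrating conditions favours the tetrasubstituted enol ether, which merges both C2 epimers into one compound; the stereocentre β to the carbonyl is not enolisable and is untouched.

Step 5
Reactants: 6 (4R)-1-methyl-4-[(2R)-6-methylhept-5-en-2-yl]-2-(trimethylsilyloxy)cyclohex-1-ene; 7 diallyl carbonate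
Product: 8 (2R,5R)-2-methyl-5-[(2R)-6-methylhept-5-en-2-yl]-2-(prop-2-en-1-yl)cyclohexan-1-one (allyl cis to the ring side chain)
Conditions: Pd2(dba)3 (cat.), (R)-t-BuPHOX (cat.), Bu4N[Ph3SiF2] (35 mol%), THF, 25 °C
Reagents that add atoms: none
Why: Tsuji–Trost-type enantioselective allylation of a fluoride-activated tetrasubstituted silyl enol ether through an allylpalladium enolate; the (R)-phosphinooxazoline ligand (chosen by analogy with the parent 2-methylcyclohexanone series) and the substrate's own preference for axial bond formation cis to the equatorial side chain should both deliver allyl to the β face and set quaternary C2.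

Step 6
Reactants: 8 (2R,5R)-2-methyl-5-[(2R)-6-methylhept-5-en-2-yl]-2-(prop-2-en-1-yl)cyclohexan-1-one; 9 trimethyl orthoformate
Product: 11 (2R,5S,6R)-6-(dimethoxymethyl)-2-methyl-5-[(2R)-6-methylhept-5-en-2-yl]-2-(prop-2-en-1-yl)cyclohexan-1-one, via trimethylsilyl enol ether 10 (not isolated)
Conditions: LiN(i-Pr)2, THF, −78 °C; TMSCl; solvent change; then 9, TMSOTf (cat.), CH2Cl2, −78 °C
Reagents that add atoms: none
Why: Deprotonation can occur only at C6 because C2 is quaternary; the silyl enol ether then undergoes a Mukaiyama-type alkylation by the dimethoxycarbenium ion, which should enter trans to the axial allyl group and end equatorial (α), and the silyl enol ether is far more nucleophilic than either alkene.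

Step 7
Reactants: 11 (2R,5S,6R)-6-(dimethoxymethyl)-2-methyl-5-[(2R)-6-methylhept-5-en-2-yl]-2-(prop-2-en-1-yl)cyclohexan-1-one
Product: 12 (1S,2R,5S,6S)-6-(dimethoxymethyl)-2-methyl-5-[(2R)-6-methylhept-5-en-2-yl]-2-(prop-2-en-1-yl)cyclohexan-1-ol (hydroxyl α: cis to the C2 methyl, trans to allyl)
Conditions: LiBH(s-Bu)3 (L-Selectride), THF, −78 °C; sat. aq. NH4Cl
Reagents that add atoms: none
Why: Steric approach control in a bulky trialkylborohydride reduction: in the chair with side chain and acetal equatorial, the α face of C1 is screened by the axial hydrogens on C7 and C9, so hydride should come along the equatorial direction from the β face and give the axial α-alcohol, as is usual for ketones flanked by a quaternary carbon with an axial alkyl group (4,4-dimethyl-3-keto triterpenoids).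

Step 8
Reactants: 12 (1S,2R,5S,6S)-6-(dimethoxymethyl)-2-methyl-5-[(2R)-6-methylhept-5-en-2-yl]-2-(prop-2-en-1-yl)cyclohexan-1-ol; 13 carbon monoxide; 9 trimethyl orthoformate
Product: 15 ring B alcohol bis(dimethyl acetal) (12 with the allyl group turned into a 4,4-dimethoxybutyl chain), via chain aldehyde 14 (not isolated)
Conditions: Rh(acac)(CO)2 (cat.), Xantphos (cat.), CO/H2 (1:1, 10 bar), toluene, 60 °C; then 9, PPTS (cat.), MeOH, rt
Reagents that add atoms: none
Why: Linear-selective rhodium/bisphosphine hydroformylation of the monosubstituted alkene adds the last chain carbon (the future C5 formyl carbon) while the trisubstituted alkene stays inert; acetalisation in the same flask protects the aldehyde, and the hydroxyl is trans to the chain and cannot form a lactol.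

Step 9
Reactants: 15 ring B alcohol bis(dimethyl acetal)
Product: 17 ring B bis(methyl enol ether) (C1 α-triethylsilyloxy; C2 α-methyl and β-(4-methoxybut-3-en-1-yl); C6 exocyclic methoxymethylidene; C7 β side chain; both enol ether geometries), via triethylsilyl ether 16 (not isolated)
Conditions: TESOTf (1.2 equiv), i-Pr2NEt (6 equiv), CH2Cl2, −78 °C; then TMSOTf (2.6 equiv), −20 °C → rt; aq. NaOH
Reagents that add atoms: triethylsilyl trifluoromethanesulfonate, CC[Si](CC)(CC)OS(=O)(=O)C(F)(F)F
Why: The silyl triflate first silylates the hindered alcohol; silyl triflate then ionises each dimethyl acetal to an oxocarbenium ion that the hindered amine deprotonates at C5 or C6 (the known silyl triflate/amine conversion of acetals into enol ethers); geometry is irrelevant, and any acetal ionised early by the first triflate leads to the same product.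

Step 10
Reactants: 17 ring B bis(methyl enol ether)
Product: 18 bicyclo[3.3.1]nonane bis(dimethyl acetal) (C1 α-triethylsilyloxy; C2 methyl; C5 and C6 dimethoxymethyl, C5 epimers; C7 β side chain)
Conditions: reticulated vitreous carbon anode, Pt cathode, undivided cell, constant current (about 2.2 F/mol), 0.1 M LiClO4, MeOH/CH2Cl2 (1:4), 2,6-lutidine, rt
Reagents that add atoms: methanol, CO
Why: At the carbon anode the more electron-rich, trisubstituted exocyclic enol ether at C6 should lose one electron to give a radical cation. Its oxygen-free carbon C6 is attacked by the nucleophilic oxygen-free carbon C5 of the chain enol ether, which forms C5–C6; the α-methoxy radical left behind is oxidised again, both oxocarbenium ions are captured by methanol as dimethyl acetals, protons are reduced to hydrogen at the cathode and 2,6-lutidine buffers the anode region. The closest known reaction type is the intramolecular anodic coupling of bis(enol ethers) to masked 1,4-dicarbonyl compounds, which is known to tolerate the formation of quaternary carbons. Ring A closes in the 6-exo mode with respect to both double bonds, as a chair that bridges the 1,3-diaxial positions C2 and C6 of ring B. The new stereocentre C6 is controlled by the three-carbon tether, which is anchored on the β face at C2 (set in step 5) and can reach C6 only from that face; the ring B chair this requires (chain and C1 silyloxy axial, C7 side chain equatorial) should also be the preferred one. C5 forms as a mixture that step 13 erases, and neither enol ether geometry matters. The step needs the enol ethers to be oxidised in preference to the trisubstituted alkene, which their lower oxidation potential secures under constant-current control, and it needs ring closure to outrun methanol capture at C6, which the pre-organised axial chain and the six-membered transition state favour.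

Step 11
Reactants: 18 bicyclo[3.3.1]nonane bis(dimethyl acetal)
Product: 19 hydroxy dialdehyde (C1 α-hydroxyl; C5 and C6 formyl, C5 epimers; otherwise as 18)
Conditions: 1 M aq. HCl, THF, rt
Reagents that add atoms: water, O
Why: Acid-catalysed hydrolysis of both acetals through oxocarbenium ions and protodesilylation of the triethylsilyl ether in one operation; C6 has no α-hydrogen and C1 is flanked by two quaternary carbons, so dehydration is impossible, and only the irrelevant C5 centre can epimerise.

Step 12
Reactants: 19 hydroxy dialdehyde
Product: 20 acetoxy dialdehyde (19 with C1 α-acetoxy)
Conditions: Ac2O, DMAP, pyridine, CH2Cl2, rt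
Reagents that add atoms: acetic anhydride, CC(=O)OC(C)=O
Why: DMAP-catalysed acylation of the secondary alcohol; the aldehydes are inert to the acylpyridinium ion at room temperature, and the β-acetoxy aldehyde so formed cannot eliminate because C6 is quaternary.

Step 13
Reactants: 20 acetoxy dialdehyde
Product: 22 target CNP0299929.2 ((1R,2R,6R,7S)-1-acetoxy-2-methyl-7-[(2R)-6-methylhept-5-en-2-yl]bicyclo[3.3.1]non-4-ene-5,6-dicarbaldehyde in the locants used here), via trimethylsilyl enol ether 21 (not isolated)
Conditions: TMSOTf, Et3N, CH2Cl2, 0 °C; then Pd(OAc)2 (1.1 equiv), MeCN, rt
Reagents that add atoms: none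
Why: Saegusa–Ito oxidation: only the C5 aldehyde can enolise, so silylation is regiospecific; divalent palladium forms the C5-bound enolate, and β-hydride elimination can use only a C4 hydrogen because C6 is quaternary, giving the C4=C5 enal and merging the C5 epimers.

## Compound list

1 | (R)-xanthorrhizol, 2-methyl-5-[(2R)-6-methylhept-5-en-2-yl]phenol | Cc1ccc(cc1O)[C@H](C)CCC=C(C)C | starting material
2 | (R)-xanthorrhizol methyl ether, 2-methoxy-1-methyl-4-[(2R)-6-methylhept-5-en-2-yl]benzene | COc1cc(ccc1C)[C@H](C)CCC=C(C)C | intermediate
3 | dihydroanisole, 1-methoxy-2-methyl-5-[(2R)-6-methylhept-5-en-2-yl]cyclohexa-1,4-diene | COC1=C(C)CC=C(C1)[C@H](C)CCC=C(C)C | intermediate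
4 | 6-methyl-3-[(2R)-6-methylhept-5-en-2-yl]cyclohex-2-en-1-one (C6 epimers) | CC1CCC(=CC1=O)[C@H](C)CCC=C(C)C | intermediate
5 | (5R)-2-methyl-5-[(2R)-6-methylhept-5-en-2-yl]cyclohexan-1-one (C2 epimers) | CC1CC[C@@H]([C@H](C)CCC=C(C)C)CC1=O | intermediate
6 | (4R)-1-methyl-4-[(2R)-6-methylhept-5-en-2-yl]-2-(trimethylsilyloxy)cyclohex-1-ene | CC1=C(O[Si](C)(C)C)C[C@@H](CC1)[C@H](C)CCC=C(C)C | intermediate
7 | diallyl carbonate | C=CCOC(=O)OCC=C | starting material
8 | (2R,5R)-2-methyl-5-[(2R)-6-methylhept-5-en-2-yl]-2-(prop-2-en-1-yl)cyclohexan-1-one | O=C1[C@@](C)(CC=C)CC[C@@H]([C@H](C)CCC=C(C)C)C1 | intermediate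
9 | trimethyl orthoformate | COC(OC)OC | starting material
10 | trimethylsilyl enol ether of 8 (enol double bond toward C6) | C=CC[C@@]1(C)CC[C@@H]([C@H](C)CCC=C(C)C)C=C1O[Si](C)(C)C | intermediate
11 | (2R,5S,6R)-6-(dimethoxymethyl)-2-methyl-5-[(2R)-6-methylhept-5-en-2-yl]-2-(prop-2-en-1-yl)cyclohexan-1-one | O=C1[C@@](C)(CC=C)CC[C@@H]([C@H](C)CCC=C(C)C)[C@@H]1C(OC)OC | intermediate
12 | (1S,2R,5S,6S)-6-(dimethoxymethyl)-2-methyl-5-[(2R)-6-methylhept-5-en-2-yl]-2-(prop-2-en-1-yl)cyclohexan-1-ol | O[C@@H]1[C@@](C)(CC=C)CC[C@@H]([C@H](C)CCC=C(C)C)[C@@H]1C(OC)OC | intermediate
13 | carbon monoxide | [C-]#[O+] | starting material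
14 | chain aldehyde (12 with the allyl group turned into a 4-oxobutyl chain) | O[C@@H]1[C@@](C)(CCCC=O)CC[C@@H]([C@H](C)CCC=C(C)C)[C@@H]1C(OC)OC | intermediate
15 | ring B alcohol bis(dimethyl acetal) (4,4-dimethoxybutyl chain on C2, dimethoxymethyl on C6) | O[C@@H]1[C@@](C)(CCCC(OC)OC)CC[C@@H]([C@H](C)CCC=C(C)C)[C@@H]1C(OC)OC | intermediate
16 | triethylsilyl ether of 15 | CC[Si](CC)(CC)O[C@@H]1[C@@](C)(CCCC(OC)OC)CC[C@@H]([C@H](C)CCC=C(C)C)[C@@H]1C(OC)OC | intermediate
17 | ring B bis(methyl enol ether), C1 triethylsilyl ether (enol ether geometries mixed) | CC[Si](CC)(CC)O[C@@H]1[C@@](C)(CCC=COC)CC[C@@H]([C@H](C)CCC=C(C)C)C1=COC | intermediate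
18 | bicyclo[3.3.1]nonane 5,6-bis(dimethoxymethyl) compound, C1 triethylsilyl ether (C5 epimers) | CC[Si](CC)(CC)O[C@@H]1[C@@]2(C)CCC(C(OC)OC)[C@]1(C(OC)OC)[C@H]([C@H](C)CCC=C(C)C)CC2 | intermediate
19 | hydroxy dialdehyde, bicyclo[3.3.1]nonane-5,6-dicarbaldehyde with free C1 hydroxyl (C5 epimers) | O[C@@H]1[C@@]2(C)CCC(C=O)[C@]1(C=O)[C@H]([C@H](C)CCC=C(C)C)CC2 | intermediate
20 | acetoxy dialdehyde (C5 epimers) | CC(=O)O[C@@H]1[C@@]2(C)CCC(C=O)[C@]1(C=O)[C@H]([C@H](C)CCC=C(C)C)CC2 | intermediate
21 | C5 trimethylsilyl enol ether of 20 | CC(=O)O[C@@H]1[C@@]2(C)CCC(=CO[Si](C)(C)C)[C@]1(C=O)[C@H]([C@H](C)CCC=C(C)C)CC2 | intermediate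
22 | CNP0299929.2 | CC(=O)O[C@@H]1[C@@]2(C)CC=C(C=O)[C@]1(C=O)[C@H]([C@H](C)CCC=C(C)C)CC2 | target

## Step count and least certain steps

Total step count: 13 steps. Longest linear sequence: 13 steps (1 → 22); the route is fully linear.

**Step 10 (key step).** Methanol may capture the C6 radical cation before ring closure, because closing onto a carbon that becomes quaternary and is flanked on both sides is slow. Some oxidation of the side-chain alkene could occur if the current is not stopped in time. The fallback replaces the electrode by a one-electron metal oxidant in a medium without alcohol, and the methyl enol ethers by silyl enol ethers. It sets out from 15. Silylation with TBSOTf and 2,6-lutidine would give the tert-butyldimethylsilyl ether bis(acetal) F1. Mild hydrolysis (PPTS, wet acetone) would give the ring B dialdehyde F2. TBSOTf and Et3N would give the threefold silylated bis(silyl enol ether) F3. Oxidation with (NH4)2Ce(NO3)6 and NaHCO3 in MeCN, in which tetravalent cerium removes one electron from a silyl enol ether and the silyl groups leave as the cationic fragments, would give the silyl-protected bicyclic dialdehyde F4. Aqueous HF in MeCN would remove the silyl ether and return the material to the route at 19. This path also does without the acetal elimination of step 9.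

**Step 7.** Facial selectivity may be eroded if the axial allyl group on C2 hinders the equatorial approach of the bulky hydride more than expected, so that attack from the α face gives the equatorial alcohol. The fallback changes the control element from substrate to catalyst. Starting from 11, a Corey–Bakshi–Shibata reduction (oxazaborolidine, BH3·SMe2) would be used, choosing the catalyst enantiomer that treats quaternary C2 as the large flank and delivers hydride to the β face. It returns to the route at 12.

**Step 3.** Facial selectivity at C7 may be poor if the adjacent C1′ centre opposes the ligand, or hydride transfer may be slow because the β-substituent is a branched alkyl group. The fallback changes the activation mode. Starting from 4, an iminium-catalysed transfer hydrogenation with a Hantzsch ester and a chiral amine salt would be used, in which the organocatalyst selects the face. It returns to the route at 5.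

**Step 5.** C–C bond formation at the hindered tetrasubstituted enolate carbon may be slow, allowing protodesilylation to 5, and diastereocontrol at C2 may be incomplete. The fallback drops the catalyst. Starting from 6, MeLi would cleave the silyl enol ether to the regio-defined lithium enolate, which would be alkylated with allyl bromide under substrate control (axial attack cis to the equatorial side chain). It returns to the route at 8.

**Step 12.** Acylation of the hindered C1 hydroxyl may be slow, so that enol acetate or acylal formation at the aldehydes competes. The 1,4-dialdehyde may also be partly tied up as a cyclic hydrate. The fallback changes the order of events so that the acylation is done while both aldehydes are still acetals. It sets out from 18. Bu4NF in THF would give the hydroxy bis(acetal) F5. Ac2O and DMAP, with heating if needed, would give the acetoxy bis(acetal) F6. Aqueous HCl in THF would hydrolyse the acetals and return the material to the route at 20.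

## Further compounds

F1 | step 10 | tert-butyldimethylsilyl ether of 15 | CC(C)(C)[Si](C)(C)O[C@@H]1[C@@](C)(CCCC(OC)OC)CC[C@@H]([C@H](C)CCC=C(C)C)[C@@H]1C(OC)OC
F2 | step 10 | ring B dialdehyde, C1 tert-butyldimethylsilyl ether (C6 epimers) | CC(C)(C)[Si](C)(C)O[C@@H]1[C@@](C)(CCCC=O)CC[C@@H]([C@H](C)CCC=C(C)C)C1C=O
F3 | step 10 | ring B bis(tert-butyldimethylsilyl enol ether), C1 tert-butyldimethylsilyl ether | CC(C)(C)[Si](C)(C)O[C@@H]1[C@@](C)(CCC=CO[Si](C)(C)C(C)(C)C)CC[C@@H]([C@H](C)CCC=C(C)C)C1=CO[Si](C)(C)C(C)(C)C
F4 | step 10 | bicyclo[3.3.1]nonane-5,6-dicarbaldehyde, C1 tert-butyldimethylsilyl ether (C5 epimers) | CC(C)(C)[Si](C)(C)O[C@@H]1[C@@]2(C)CCC(C=O)[C@]1(C=O)[C@H]([C@H](C)CCC=C(C)C)CC2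
F0 | step 7 | none | none
F0 | step 3 | none | none
F0 | step 5 | none | none
F5 | step 12 | hydroxy bis(dimethyl acetal) (18 without the silyl group) | O[C@@H]1[C@@]2(C)CCC(C(OC)OC)[C@]1(C(OC)OC)[C@H]([C@H](C)CCC=C(C)C)CC2
F6 | step 12 | acetoxy bis(dimethyl acetal) | CC(=O)O[C@@H]1[C@@]2(C)CCC(C(OC)OC)[C@]1(C(OC)OC)[C@H]([C@H](C)CCC=C(C)C)CC2
A1 | alternative 1 | bridgehead-bromo bicyclo[4.3.1]dec-3-en-10-one, product of the (4+3) step | O=C1[C@@]2(C)CC=C(CO[Si](C)(C)C(C)(C)C)C(O[Si](C)(C)C)[C@]1(Br)[C@H]([C@H](C)CCC=C(C)C)CC2
A2 | alternative 1 | ring B 6,6-dibromo-2-methyl ketone (C2 epimers) | CC1CC[C@@H]([C@H](C)CCC=C(C)C)C(Br)(Br)C1=O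
A3 | alternative 1 | 2-[(tert-butyldimethylsilyloxy)methyl]-1-(trimethylsilyloxy)buta-1,3-diene | C=CC(CO[Si](C)(C)C(C)(C)C)=CO[Si](C)(C)C
A4 | alternative 2 | bicyclo[3.3.1]nonenol with the C1 hydroxyl over the alkene bridge, product of the ene step | O[C@H]1[C@@]2(C)CC=C(CO[Si](C)(C)C(C)(C)C)[C@]1(CO[Si](C)(C)C(C)(C)C)[C@H]([C@H](C)CCC=C(C)C)CC2
A5 | alternative 2 | cyclooctene aldehyde with tetrasubstituted C5=C6 alkene | O=C[C@@]1(C)CC/C(CO[Si](C)(C)C(C)(C)C)=C(CO[Si](C)(C)C(C)(C)C)\[C@H]([C@H](C)CCC=C(C)C)CC1
A6 | alternative 3 | 6-nitromethyl bicyclo[3.3.1]nonene carbaldehyde, product of the domino step | CC(=O)O[C@@H]1[C@@]2(C)CC=C(C=O)[C@]1(C[N+](=O)[O-])[C@H]([C@H](C)CCC=C(C)C)CC2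
A7 | alternative 3 | ring B cyclohexylidene acetaldehyde with a 2-oxoethyl group on C2 and C1 acetate | CC(=O)O[C@@H]1[C@@](C)(CC=O)CC[C@@H]([C@H](C)CCC=C(C)C)C1=CC=O
A8 | alternative 3 | nitromethane | C[N+](=O)[O-]
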